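Everything rests on building ring B last from two partners, by cutting C2'–C3', C4'–C5' and C1'–C2'. The feature exploited is that the C2' phenol and the C4' aryloxy oxygen stand 1,3 across unsubstituted C3'–H, with C5'–OMe para to C2'–OH. This maps onto a ketene carbonyl carbon bonded to the CH terminus of an O-aryl ethynyl ether. In one operation the E-methoxy(vinyl)ketene adds to ring A ethynyl ether 13. The ketene is freed from 21, an acyclic 2-methoxyglutaconate half acid chloride with heptyl cis to its benzyl ester. The cyclobutenone opens and recloses to pentasubstituted ring B, with the diaryl ether in place, C5'–O methylated and C2'–OH free. One hydrogenolysis of both benzyl esters ends the route.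

Key step: step 12

Numbering: ring A = C1 (CO2H), C2 (heptyl), C4 (OMe), C6 (ether O). Ring B = C1' (CO2H), C2' (OH), C3' (H), C4' (ether O), C5' (OMe), C6' (heptyl).
Remark on stereochemistry: the target has no stereocentre and its diaryl ether axis rotates freely, so there is no enantiomer to select. The only stereochemical element of the route is the E geometry carried from 16 to 22.
Assumption: tert-butyl methoxyacetate 17 and benzyl diazoacetate 14 (toluene solution) are taken as catalogue compounds.

Step 1
Reactants: 1 octanal; 2 1-(triphenyl-λ5-phosphanylidene)propan-2-one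
Product: 3 (E)-undec-3-en-2-one
Conditions: CH2Cl2, reflux
Reagents that add atoms: none
Why: Wittig olefination with a stabilised acyl ylide is reliably E-selective for unbranched aldehydes and avoids the self-aldol side reactions of a base-mediated acetone condensation.

Step 2
Reactants: 3 (E)-undec-3-en-2-one; 4 dibenzyl malonate
Product: 5 benzyl 2-heptyl-4,6-dioxocyclohexane-1-carboxylate (keto/enol and cis/trans mixture)
Conditions: NaH (1.1 equiv), BnOH (0.1 equiv), THF, 0 °C to reflux; then 1 M HCl
Reagents that add atoms: none
Why: Tandem Michael addition and intramolecular Claisen (Dieckmann-type) condensation is the classical entry to 6-alkyl dihydroresorcylates, the dibenzyl malonate installs the final ester directly, and the two new stereocentres need no control because step 3 erases them.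

Step 3
Reactants: 5 benzyl 2-heptyl-4,6-dioxocyclohexane-1-carboxylate
Product: 6 benzyl 2-heptyl-4,6-dihydroxybenzoate
Conditions: I2 (20 mol %), DMSO, 80 °C
Reagents that add atoms: none
Why: Iodine-catalysed oxidative aromatisation of a cyclohexane-1,3-dione (α-iodination, loss of HI, DMSO as terminal oxidant) gives the resorcylate without stoichiometric halogen on the ring and without a hydrogen-transfer catalyst that would endanger the benzyl ester.

Step 4
Reactants: 6 benzyl 2-heptyl-4,6-dihydroxybenzoate
Product: 7 benzyl 2-heptyl-6-hydroxy-4-methoxybenzoate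
Conditions: MeI (1.05 equiv), K2CO3, acetone, reflux
Reagents that add atoms: iodomethane, CI
Why: Williamson etherification should be selective for the free, more acidic para hydroxyl, because the ortho hydroxyl is tied up in a hydrogen bond to the ester carbonyl.

Step 5
Reactants: 7 benzyl 2-heptyl-6-hydroxy-4-methoxybenzoate; 8 trichloroethylene
Product: 10 benzyl 2-{[(E)-1,2-dichloroethenyl]oxy}-6-heptyl-4-methoxybenzoate, via dichloroacetylene 9 (not isolated)
Conditions: K2CO3, DMF, 70 °C, closed vessel under N2
Reagents that add atoms: none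
Why: Base-induced loss of HCl from 8 followed by anti addition of the phenoxide to the transient haloalkyne (nucleophilic vinylation) is the general route to aryl (E)-1,2-dichlorovinyl ethers, and the carbanion formed points away from the ortho ester.

Step 6
Reactants: 10 benzyl 2-{[(E)-1,2-dichloroethenyl]oxy}-6-heptyl-4-methoxybenzoate
Product: 13 benzyl 2-(ethynyloxy)-6-heptyl-4-methoxybenzoate, via chloroethynyl ether 11 (not isolated), via lithium acetylide 12 (not isolated)
Conditions: n-BuLi (2.1 equiv), THF, −78 °C; H2O/THF at −78 °C; cold work-up at pH 7–8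
Reagents that add atoms: none
Why: This is the known dichlorovinyl ether route to terminal ynol ethers, in which vinylic deprotonation with loss of LiCl gives 11 and chlorine–lithium exchange gives 12, both much faster at −78 °C than addition of butyllithium to the doubly ortho-substituted, twisted benzoate, and the linear acetylide cannot reach the neighbouring ester before it is protonated.

Step 7
Reactants: 1 octanal; 14 benzyl diazoacetate
Product: 15 benzyl 3-oxodecanoate
Conditions: SnCl2 (10 mol %), CH2Cl2, rt
Reagents that add atoms: none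
Why: In the Roskamp reaction the diazo ester adds to the Lewis-acid-activated aldehyde, and a 1,2-hydride shift with loss of N2 gives the β-keto ester in one step.

Step 8
Reactants: 15 benzyl 3-oxodecanoate
Product: 16 benzyl (E)-3-{[(trifluoromethyl)sulfonyl]oxy}dec-2-enoate
Conditions: Tf2O, aq Me4NOH, hexanes, 5 °C
Reagents that add atoms: trifluoromethanesulfonic anhydride, O=S(=O)(OS(=O)(=O)C(F)(F)F)C(F)(F)F
Why: O-sulfonylation of the β-keto ester enolate under biphasic Schotten–Baumann conditions should be E-selective, because the non-coordinating ammonium counter-ion favours the open, dipole-minimised enolate and places OTf trans to the ester, the opposite of the chelated lithium enolate.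

Step 9
Reactants: 16 benzyl (E)-3-{[(trifluoromethyl)sulfonyl]oxy}dec-2-enoate; 17 tert-butyl methoxyacetate
Product: 19 1-benzyl 5-tert-butyl (E)-3-heptyl-4-methoxypent-2-enedioate (racemic), via chlorozinc enolate 18 (not isolated)
Conditions: 17, LDA, THF, −78 °C; ZnCl2, to 0 °C; then 16, Pd(dba)2 (3 mol %), Q-Phos (3 mol %), THF, rt
Reagents that add atoms: none
Why: Negishi-type coupling of a Reformatsky-type zinc ester enolate with an alkenyl triflate proceeds with retention, so C4 takes the place of OTf trans to the benzyl ester, the weakly basic zinc enolate should leave the doubly activated C4–H of the product untouched (no migration or scrambling of the alkene), and the new C4 stereocentre is racemic and disappears in step 12.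

Step 10
Reactants: 19 1-benzyl 5-tert-butyl (E)-3-heptyl-4-methoxypent-2-enedioate
Product: 20 (E)-5-(benzyloxy)-3-heptyl-2-methoxy-5-oxopent-3-enoic acid (racemic)
Conditions: TFA/CH2Cl2 1:3, 0 °C to rt
Reagents that add atoms: none
Why: Acidolysis of the tert-butyl ester through the tert-butyl cation leaves the benzyl enoate and the methyl ether intact, and no base touches the acidic C–H.

Step 11
Reactants: 20 (E)-5-(benzyloxy)-3-heptyl-2-methoxy-5-oxopent-3-enoic acid
Product: 21 benzyl (E)-5-chloro-3-heptyl-4-methoxy-5-oxopent-2-enoate, equal to benzyl (E)-4-(chlorocarbonyl)-3-heptyl-4-methoxybut-2-enoate (racemic)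
Conditions: 1-chloro-N,N,2-trimethylprop-1-en-1-amine (1.1 equiv), CH2Cl2, 0 °C to rt; concentrate, use at once
Reagents that add atoms: 1-chloro-N,N,2-trimethylprop-1-en-1-amine, CC(C)=C(Cl)N(C)C
Why: Acid chloride formation with an α-chloroenamine runs under neutral conditions without HCl or amine, so neither enolisation nor E/Z leakage is expected, and the amide by-product is inert in the next step.

Step 12
Reactants: 13 benzyl 2-(ethynyloxy)-6-heptyl-4-methoxybenzoate; 21 benzyl (E)-5-chloro-3-heptyl-4-methoxy-5-oxopent-2-enoate
Product: 26 benzyl 4-{2-[(benzyloxy)carbonyl]-3-heptyl-5-methoxyphenoxy}-2-heptyl-6-hydroxy-3-methoxybenzoate, via vinylketene 22 (not isolated), via cyclobutenone 23 (not isolated), via dienylketene 24 (not isolated), via cyclohexadienone 25 (not isolated)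
Conditions: 13 (1.0 equiv), iPr2NEt (1.6 equiv), toluene, 25 °C, 21 (1.3 equiv) added by syringe pump over 4 h; then 100 °C, 3 h
Reagents that add atoms: none
Why: Proposed new method: iPr2NEt strips HCl from 21, whose C–H is activated by both the acyl chloride and the vinylogous ester, and the carbonyl carbon of E-vinylketene 22 is attacked by the nucleophilic CH terminus of 13, the zwitterion collapsing stepwise at the oxygen-stabilised cationic carbon to cyclobutenone 23 (bonds C2'–C3' and C4'–C5'). Heating breaks the former ketene C=C bond of 23 by conrotatory 4π opening in which the donor methoxy group rotates outward and the alkenyl arm inward, which gives dienylketene 24 in the only geometry that can cyclise. Ring B then closes by disrotatory 6π electrocyclisation between ketene carbon C2' and ester-bearing C1' (H inside and CO2Bn outside thanks to the E alkene), and β-keto ester 25 enolises irreversibly to the hydrogen-bonded phenol 26. The closest known reaction types are the Danheiser benzannulation of vinylketenes with alkoxyalkynes and the Moore rearrangement of 4-alkenyl-4-alkoxycyclobutenones; untested here are ketene release by dehydrochlorination, an ester on the vinyl terminus and an aryl ynol ether as ketenophile. The selectivity needed is regiochemical and is fixed by the polarity of 13, which sets OAr beside OMe and CH beside the phenol, while approach of 13 on the methoxy side of the ketene keeps the cationic carbon away from C1' and disfavours a direct [4+2] closure, and the E geometry excludes oxa-6π closure onto the ester carbonyl. No stereocentre has to be controlled, since C4 of 23 and C1' of 25 are transient and vanish on aromatisation.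

Step 13
Reactants: 26 benzyl 4-{2-[(benzyloxy)carbonyl]-3-heptyl-5-methoxyphenoxy}-2-heptyl-6-hydroxy-3-methoxybenzoate
Product: 27 4-(2-carboxy-3-heptyl-5-methoxyphenoxy)-2-heptyl-6-hydroxy-3-methoxybenzoic acid (target)
Conditions: H2 (1 atm), 10 % Pd/C, EtOAc, rt
Reagents that add atoms: none
Why: Catalytic hydrogenolysis frees both hindered carboxyl groups under neutral conditions at room temperature, which avoids forcing hydrolysis and decarboxylation of the electron-rich salicylic acid ring B and leaves the diaryl ether and the methyl ethers untouched.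

Compound list
1 | octanal | CCCCCCCC=O | starting material
2 | 1-(triphenyl-λ5-phosphanylidene)propan-2-one | CC(=O)C=P(c1ccccc1)(c1ccccc1)c1ccccc1 | starting material
3 | (E)-undec-3-en-2-one | CCCCCCC/C=C/C(C)=O | intermediate
4 | dibenzyl malonate | O=C(CC(=O)OCc1ccccc1)OCc1ccccc1 | starting material
5 | benzyl 2-heptyl-4,6-dioxocyclohexane-1-carboxylate (stereoisomer and tautomer mixture) | CCCCCCCC1CC(=O)CC(=O)C1C(=O)OCc1ccccc1 | intermediate
6 | benzyl 2-heptyl-4,6-dihydroxybenzoate | CCCCCCCc1cc(O)cc(O)c1C(=O)OCc1ccccc1 | intermediate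
7 | benzyl 2-heptyl-6-hydroxy-4-methoxybenzoate | CCCCCCCc1cc(OC)cc(O)c1C(=O)OCc1ccccc1 | intermediate
8 | trichloroethylene | ClC=C(Cl)Cl | starting material
9 | dichloroacetylene | ClC#CCl | intermediate (not isolated)
10 | benzyl 2-{[(E)-1,2-dichloroethenyl]oxy}-6-heptyl-4-methoxybenzoate | CCCCCCCc1cc(OC)cc(O/C(Cl)=C\Cl)c1C(=O)OCc1ccccc1 | intermediate
11 | benzyl 2-[(chloroethynyl)oxy]-6-heptyl-4-methoxybenzoate | CCCCCCCc1cc(OC)cc(OC#CCl)c1C(=O)OCc1ccccc1 | intermediate (not isolated)
12 | lithium acetylide of 13 | CCCCCCCc1cc(OC)cc(OC#C[Li])c1C(=O)OCc1ccccc1 | intermediate (not isolated)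
13 | benzyl 2-(ethynyloxy)-6-heptyl-4-methoxybenzoate | C#COc1cc(OC)cc(CCCCCCC)c1C(=O)OCc1ccccc1 | intermediate
14 | benzyl diazoacetate | [N-]=[N+]=CC(=O)OCc1ccccc1 | starting material
15 | benzyl 3-oxodecanoate | CCCCCCCC(=O)CC(=O)OCc1ccccc1 | intermediate
16 | benzyl (E)-3-{[(trifluoromethyl)sulfonyl]oxy}dec-2-enoate | CCCCCCC/C(OS(=O)(=O)C(F)(F)F)=C\C(=O)OCc1ccccc1 | intermediate
17 | tert-butyl methoxyacetate | COCC(=O)OC(C)(C)C | starting material
18 | chlorozinc enolate of 17 (drawn C-bound) | COC([Zn]Cl)C(=O)OC(C)(C)C | intermediate (not isolated)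
19 | 1-benzyl 5-tert-butyl (E)-3-heptyl-4-methoxypent-2-enedioate (racemic) | O=C(OC(C)(C)C)C(OC)/C(CCCCCCC)=C/C(=O)OCc1ccccc1 | intermediate
20 | (E)-5-(benzyloxy)-3-heptyl-2-methoxy-5-oxopent-3-enoic acid (racemic) | O=C(O)C(OC)/C(CCCCCCC)=C/C(=O)OCc1ccccc1 | intermediate
21 | benzyl (E)-5-chloro-3-heptyl-4-methoxy-5-oxopent-2-enoate (racemic) | O=C(Cl)C(OC)/C(CCCCCCC)=C/C(=O)OCc1ccccc1 | intermediate
22 | benzyl (E)-3-heptyl-4-methoxy-5-oxopenta-2,4-dienoate (vinylketene) | O=C=C(OC)/C(CCCCCCC)=C/C(=O)OCc1ccccc1 | intermediate (not isolated)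
23 | benzyl (E)-3-[2-(ring A aryloxy)-1-methoxy-4-oxocyclobut-2-en-1-yl]dec-2-enoate (racemic) | O=C1C=C(Oc2cc(OC)cc(CCCCCCC)c2C(=O)OCc2ccccc2)C1(OC)/C(CCCCCCC)=C/C(=O)OCc1ccccc1 | intermediate (not isolated)
24 | benzyl (2E,4Z)-5-(ring A aryloxy)-3-heptyl-4-methoxy-7-oxohepta-2,4,6-trienoate (dienylketene) | O=C=C/C(Oc1cc(OC)cc(CCCCCCC)c1C(=O)OCc1ccccc1)=C(OC)\C(CCCCCCC)=C\C(=O)OCc1ccccc1 | intermediate (not isolated)
25 | benzyl 4-(ring A aryloxy)-2-heptyl-3-methoxy-6-oxocyclohexa-2,4-diene-1-carboxylate (racemic) | O=C1C=C(Oc2cc(OC)cc(CCCCCCC)c2C(=O)OCc2ccccc2)C(OC)=C(CCCCCCC)C1C(=O)OCc1ccccc1 | intermediate (not isolated)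
26 | benzyl 4-{2-[(benzyloxy)carbonyl]-3-heptyl-5-methoxyphenoxy}-2-heptyl-6-hydroxy-3-methoxybenzoate | CCCCCCCc1cc(OC)cc(Oc2cc(O)c(C(=O)OCc3ccccc3)c(CCCCCCC)c2OC)c1C(=O)OCc1ccccc1 | intermediate
27 | 4-(2-carboxy-3-heptyl-5-methoxyphenoxy)-2-heptyl-6-hydroxy-3-methoxybenzoic acid | CCCCCCCc1cc(OC)cc(Oc2cc(O)c(C(=O)O)c(CCCCCCC)c2OC)c1C(=O)O | target

Total step count: 13. Longest linear sequence: 8 (steps 1–6, 12, 13). The second arm (steps 7–11) joins at step 12.

Steps most likely to fail

1. Step 12 (new method).
- What may go wrong: the ketene may consume itself by dimerisation or oligomerisation faster than the moderately nucleophilic aryl ynol ether captures it. Reversible addition of the amine to the ketene may erode the alkene geometry and open the closure onto the ester carbonyl. The zwitterion may also close directly to a six-membered ring with the opposite orientation.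
- Fallback (known chemistry): ring B is taken from the resorcylate already in hand and the ether is made by cross-coupling. The fallback sets out from 7 and 6 and returns at 26. Phenol 7 is sulfonylated (Tf2O, pyridine, CH2Cl2) to benzyl 2-heptyl-4-methoxy-6-{[(trifluoromethyl)sulfonyl]oxy}benzoate F1. Palladium-catalysed diaryl ether coupling (Pd(OAc)2, t-BuXPhos, K3PO4, toluene, 100 °C) joins F1 to the unchelated C4 hydroxyl of 6. This gives benzyl 4-{2-[(benzyloxy)carbonyl]-3-heptyl-5-methoxyphenoxy}-2-heptyl-6-hydroxybenzoate F2, which lacks only the C5' oxygen. Elbs persulfate oxidation (K2S2O8, aq KOH, pyridine) attacks para to the only free phenol and gives the potassium C5' aryl sulfate F3. Dilute HCl hydrolyses it to the C5' hydroxy compound, benzyl 4-{2-[(benzyloxy)carbonyl]-3-heptyl-5-methoxyphenoxy}-2-heptyl-3,6-dihydroxybenzoate F4. MeI/K2CO3 then methylates the unchelated C5' hydroxyl, by the logic of step 4, to give 26.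

2. Step 9.
- What may go wrong: transmetalation or reductive elimination of the chelated α-alkoxy zinc enolate may be slow. Proton transfer from the product to the enolate may then cause migration or E/Z scrambling of the double bond.
- Fallback: carbonyl addition and neutral etherification replace the enolate coupling. The fallback sets out from 16 and returns at 19. A Nozaki–Hiyama–Kishi reaction of 16 with tert-butyl glyoxylate (CrCl2, NiCl2 cat., DMF, rt) should give 1-benzyl 5-tert-butyl (E)-3-heptyl-4-hydroxypent-2-enedioate F5 with retention of the alkene geometry. Its carbinol carbon is trans to the benzyl ester, so it cannot lactonise. O-methylation under neutral conditions (MeI, Ag2O, 4 Å sieves, CH2Cl2) gives 19.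

3. Step 6.
- What may go wrong: butyllithium may add to the benzyl ester or cause lateral deprotonation in competition with the wanted elimination and exchange. Acid-triggered hydration of the ynol ether may occur during work-up.
- Fallback: the alkyne is made by bromination and double dehydrobromination of a vinyl ether, without any organolithium reagent. The fallback sets out from 7 and returns at 13. Chan–Lam vinylation of 7 (2,4,6-trivinylcyclotriboroxane–pyridine complex, Cu(OAc)2, pyridine, CH2Cl2, air, rt) gives benzyl 2-(ethenyloxy)-6-heptyl-4-methoxybenzoate F6. Br2 in CH2Cl2 at −78 °C adds to the enol ether double bond to give benzyl 2-(1,2-dibromoethoxy)-6-heptyl-4-methoxybenzoate F7. KOt-Bu in THF (−78 °C to 0 °C) removes HBr twice, by way of benzyl 2-[(2-bromoethenyl)oxy]-6-heptyl-4-methoxybenzoate F8, and gives 13.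

Further compounds
F1 | step 12 | benzyl 2-heptyl-4-methoxy-6-{[(trifluoromethyl)sulfonyl]oxy}benzoate | CCCCCCCc1cc(OC)cc(OS(=O)(=O)C(F)(F)F)c1C(=O)OCc1ccccc1
F2 | step 12 | benzyl 4-{2-[(benzyloxy)carbonyl]-3-heptyl-5-methoxyphenoxy}-2-heptyl-6-hydroxybenzoate | CCCCCCCc1cc(OC)cc(Oc2cc(O)c(C(=O)OCc3ccccc3)c(CCCCCCC)c2)c1C(=O)OCc1ccccc1
F3 | step 12 | potassium C5' aryl sulfate of F4 | CCCCCCCc1cc(OC)cc(Oc2cc(O)c(C(=O)OCc3ccccc3)c(CCCCCCC)c2OS(=O)(=O)[O-])c1C(=O)OCc1ccccc1.[K+]
F4 | step 12 | benzyl 4-{2-[(benzyloxy)carbonyl]-3-heptyl-5-methoxyphenoxy}-2-heptyl-3,6-dihydroxybenzoate | CCCCCCCc1cc(OC)cc(Oc2cc(O)c(C(=O)OCc3ccccc3)c(CCCCCCC)c2O)c1C(=O)OCc1ccccc1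
F5 | step 9 | 1-benzyl 5-tert-butyl (E)-3-heptyl-4-hydroxypent-2-enedioate (racemic) | O=C(OC(C)(C)C)C(O)/C(CCCCCCC)=C/C(=O)OCc1ccccc1
F6 | step 6 | benzyl 2-(ethenyloxy)-6-heptyl-4-methoxybenzoate | C=COc1cc(OC)cc(CCCCCCC)c1C(=O)OCc1ccccc1
F7 | step 6 | benzyl 2-(1,2-dibromoethoxy)-6-heptyl-4-methoxybenzoate (racemic) | BrCC(Br)Oc1cc(OC)cc(CCCCCCC)c1C(=O)OCc1ccccc1
F8 | step 6 | benzyl 2-[(2-bromoethenyl)oxy]-6-heptyl-4-methoxybenzoate (E/Z mixture) | BrC=COc1cc(OC)cc(CCCCCCC)c1C(=O)OCc1ccccc1
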